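**Four questions.** You sent me 4 questions with your hunch attached, and I reckoned with one quantity, which did not reach all of them.

| flask | substrate | remark | time |
|---|---|---|---|
| red | 0.25 mM | run made earlier |  |
| flask | 0.50 mM |  | 30 min |

red run (percent of the substrate charged)

| time / min | target / % | isomer of the product / % |
|---|---|---|
| 0.500 | 31 | 3 |
| 1.00 | 22 | 5 |
| 1.50 | 16 | 5 |
| 2.00 | 12 | 8 |
| 2.50 | 8 | 8 |
| 3.00 | 7 | 5 |

(readings scatter by 1.5 percentage points)

- ratio of target to isomer of the product at 1.0 s
- ratio of target to isomer of the product at 40 s
- ratio of target to isomer of the product at 30 min
- which of target and isomer of the product there is more of at 30 min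

- candidate steps: substrate <-> isomer of the product; substrate <-> third isomer; substrate <-> dormant form; substrate <-> target; target -> over-reaction product

**My reckoning.** I compared target and isomer of the product at one moment, then asked how that comparison moved. In the red run their ratio read 10.3 at 0.500 min and 1.40 at 3.00 min. I kept 0.800 min⁻¹ as the ratio drift, the fall per minute of the natural logarithm of target over isomer of the product. It was rough, since the first isomer reading of 3% carried a scatter of 1.5 percentage points. Each candidate step links one species to one other. So if they were first-order, percentages at 0.50 mM would repeat those at 0.25 mM, and I used the drift unchanged. It put the level point, where the ratio reaches one, at 3.42 min, with the isomer of the product ahead afterwards. I gave no ratio for 30 min, which lay far later than the last reading.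

**Your forecast.** It gave 15 at 1.0 s, 7 at 40 s and 0.4 at 30 min, with isomer of the product ahead, holding that the “target is held down by its drain”. We agreed on the lead and differed in that you committed to a late ratio.

**The flask.** It gave 10.8, 6.11 and 0.0528, with isomer of the product ahead. Target and isomer of the product stood level at 3.29 min, where I had said 3.42 min. From there to 30 min the ratio's logarithm fell by 0.110 min⁻¹ on average, slower than the drift, so the drift did not carry on past the level point.

    substrate ⇌ isomer of the product (K = 25.0, k = 0.00506 s⁻¹)
    substrate ⇌ third isomer (K = 0.610, k = 0.0122 s⁻¹)
    substrate ⇌ dormant form (K = 13.0, k = 0.0435 s⁻¹)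
    substrate ⇌ target (K = 8.70, k = 0.0551 s⁻¹)
    target → over-reaction product (k = 0.0139 s⁻¹)

**Neighbour flask.** With 0.85 mM of substrate the steps were still first-order, so I carried the drift of 0.800 min⁻¹ over unchanged, and it again put the level point at 3.42 min. The computed ratio in that neighbour flask at 30 min was 0.0528, the same as in the flask with 0.50 mM, with 8.68% of the isomer of the product.

The earlier runs and the new flask are calculated for substances that don't exist; the scatter is artificial.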